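## Structural features

The target is a eudesmane-type trans-decalin (ring A: C1–C5 and C10; ring B: C5–C10) whose C1 is bonded to a benzylic methine C1′. C1′ also carries an isobutyl group and a fully substituted phloroglucinol ring with two formyl groups. Six stereocentres are present: C1′, C1, C10, C5 and C4 are contiguous and C7 on ring B stands apart. C10 is quaternary (angular methyl), C5–H is trans to that methyl, the C4 hydroxyl is axial and cis to it, and the substituents at C1 and C7 are equatorial. The two tertiary alcohols (C4 and the carbinol on C7) ionise or dehydrate under protic and Lewis acids, and the trihydroxy dialdehyde arene is electron-rich, chelating and easily oxidised, so the arene must be finished late and without strong acid. The real difficulty is twofold: the decalin with C4, C5 and C10 in the right sense relative to C1 and C7, and the congested C1′–C1 bond beside quaternary C10 with control of C1′. The key step uses the fact that carbinol carbon C4 is bonded to ring-fusion carbon C5 and that C5 and C10 carry H and methyl trans. This is the imprint of an E-configured C5=C10 alkene whose C5 attacks a C4 carbonyl while C10 is captured by C9, closing rings A and B together.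

## Logic of the disconnections

39 ⇒ 38 ⇒ 36 ⇒ 35. Three O–CH3 bonds, two aryl–CHO bonds and one further O–CH3 bond are cut. The free phloroglucinol dialdehyde is too reactive to carry, and these cuts reduce the arene to a simple dimethoxyphenol unit. The forward steps must spare two tertiary alcohols: formylation without Lewis acid and demethylation under basic, nucleophilic conditions.

35 ⇒ 31 + 32 + an isobutyl nucleophile. The aryl–C1′ and C1′–CH2 bonds are cut because both converge on one carbon that can pass through the aldehyde and ortho-quinone methide oxidation levels. The arene and the isobutyl group then come from commercial reagents and all remaining complexity sits in 31. The forward step needs ortho selectivity on the phenol and face selectivity at C1′ from the C1/C10 environment.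

31 ⇒ 30 ⇒ 28 ⇒ 27. These are adjustments only: the aldehyde from the primary alcohol, the two C–CH3 bonds of the C7 carbinol from the ester, and the saturated ring B and free primary alcohol from the C8=C9 alkene and the benzyl ether. This returns to the direct cyclisation product. The forward steps must oxidise only the primary alcohol and must not epimerise C7 while it is still allylic.

27 ⇒ 26. C4–C5 and C9–C10 are cut. Both rings and the stereocentres C4, C5 and C10 disappear, leaving an acyclic chain with only C1 and C7 stereogenic and two defined alkene geometries. The forward step needs a methyl ketone to initiate, the vinylsilane to terminate faster than the cation rearranges, and C1 and C7 to be matched (both equatorial in one chair–chair fold).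

26 ⇒ 25 ⇒ 24 ⇒ 22. The ketone is traced to a terminal alkene (C4=C15) and the methyl ester to the acid and the auxiliary imide. A ketone or ketal would not survive the titanium enolate, the organoaluminium reagent or the enolate alkylation used earlier, so the ketone is unveiled last. The forward steps need a chemoselective oxidation of the monosubstituted alkene and a non-basic route from imide to ester, because C7–H is doubly activated.

22 ⇒ 21 + 12. The C6–C7 bond is cut between the two stereogenic domains, which makes the route convergent. C7 is set by an auxiliary independently of C1. The forward step needs α-selective alkylation of a dienolate with retention of the Z-vinylsilane.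

12 ⇒ 11 ⇒ 9 ⇒ 8 ⇒ 7 ⇒ 6. The C10–CH3 and C5–C6 bonds are cut across the alkene, so the E geometry reduces to a terminal alkyne through a syn carbometalation. The alkyne carbon C5 is then removed back to the acyl carbon C10 of 6. This avoids an olefination of an epimerisable β-alkoxy methyl ketone. The forward steps need regio- and syn-selective carbometalation in which the isolated terminal alkene stays inert.

6 ⇒ 4 + 5 and 4 ⇒ 1 + 2. The C1–CH2O bond and the N-acyl bond are cut, so C1 arises from an auxiliary-controlled alkylation of a commercial acid. The forward step needs C-alkylation by the α-chloro ether (titanium enolate) and high face selectivity.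

21 ⇒ 18 + 19 and 18 ⇒ 16 ⇒ 15 ⇒ 13. The N-acyl bond is cut, the oxidation level is adjusted, the Z-alkene is traced to the alkyne and the C–Si bond is cut. The forward steps need a cis-selective semihydrogenation and an oxidation that does not move the β,γ double bond.

## Other disconnections considered

Alternative 1: The cut runs through the arene itself. Siloxyalkyne A1 and cyclobutenone A2 are heated; A2 opens to a vinylketene that adds to the alkyne, and electrocyclic opening and six-electron closure give phenol A3.
- In favour: the ynol ether polarity dictates the substitution pattern, the three oxygens emerge differentiated, and the neutral thermal conditions are safe for silylated tertiary alcohols. The congested aryl–C1′ bond is never made by a bimolecular coupling.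
- Better than the chosen plan on one point: the pericyclic cascade is better precedented than the cationic key step.
- Against: A1 already contains the whole decalin and C1′, so the decalin problem is untouched and C1′ must be set on a sensitive alkyne side chain. Two silyl protections, two formylations and removal of three different O-groups (the ethyl ether harshly) are still needed.
- Comparison: it solves the arene and not the decalin, by a concerted thermal mechanism, and it is longer in protecting-group and side-chain steps than the single three-component coupling used here.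

Alternative 2: C1–C10 and C4=C5 of ring A are cut. A Robinson-type annulation of ketone A4 with enone ester A5 under basic conditions gives tricycle A6.
- In favour: ring B comes from the chiral pool with C7 configured and the hydroxyisopropyl group latent in the cyclopropane. The quaternary C10 and the C1 carbon substituent are installed in one robust, scalable operation.
- Better than the chosen plan on two points: precedent, and step economy to a bicyclic core, which is far shorter than the fifteen steps that lead to 26.
- Against: A6 is at the wrong oxidation pattern. The C3 carbonyl must be removed, and the C4=C5 alkene must become the trans C5–H and the axial C4 carbinol with uncertain face control. The Michael regiochemistry on the doubly activated alkene and the C1 configuration must be secured, and the cyclopropane must be opened under acid.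
- Comparison: the chosen plan sets C4, C5 and C10 in one step at the final oxidation level; this one needs several corrective steps after its key step, so the overall counts are probably similar.

Alternative 3: The aryl–C1′ and C1′–CH2 bonds are cut. Aldehyde A7, magnesium phenoxide A8 and Grignard reagent A9 are united to phenol A10 through an ortho-quinone methide.
- This is the same transformation as step 20 of the chosen plan (A7 is identical with 31 and A10 with 35).
- In favour: maximal convergence, the full carbon skeleton and C1′ in one flask, and polar magnesium-templated events that are each precedented.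
- Equal or better: it is better precedented than the chosen key step, and downstream step economy is identical.
- Against: taken as the strategy it says nothing about the decalin; A7 with five stereocentres must come from elsewhere. Face selectivity at C1′ rests on substrate control only.
- Comparison: the two are complementary. The bicyclisation is ranked as the key step because it makes two rings and three stereocentres, whereas this coupling makes two bonds and one stereocentre.

Key step: step 16

Remark: locants C1–C15 follow the eudesmane skeleton (C1 carries the side chain, C4 the carbinol, C7 the hydroxyisopropyl group, C10 the angular methyl) and C1′ is the benzylic carbon. The structures of 26 and 27 map atom by atom onto the target and need no correction. The benzyl ring of 26 is its only arene and can reach the C10 cation only through a seven-membered closure, so the benzyl ether is kept.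

Step 1
Reactants: 1 hex-5-enoic acid; 2 (S)-4-benzyl-1,3-oxazolidin-2-one
Product: 4 (4S)-4-benzyl-3-(hex-5-enoyl)-1,3-oxazolidin-2-one, via hex-5-enoic pivalic anhydride 3 (not isolated)
Conditions: t-BuCOCl, Et3N, THF, −20 °C; then LiCl, 2, −20 °C → rt
Reagents that add atoms: none
Why: Mixed-anhydride N-acylation of the oxazolidinone under LiCl/Et3N activation; the terminal alkene serves as a latent methyl ketone that tolerates the Lewis acids and organometallics of the next steps.

Step 2
Reactants: 4 (4S)-4-benzyl-3-(hex-5-enoyl)-1,3-oxazolidin-2-one; 5 benzyl chloromethyl ether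
Product: 6 (4S)-4-benzyl-3-[(2R)-2-[(benzyloxy)methyl]hex-5-enoyl]-1,3-oxazolidin-2-one
Conditions: TiCl4, i-Pr2NEt, CH2Cl2, 0 °C; then 5, 0 °C
Reagents that add atoms: none
Why: Evans asymmetric alkylation through the chelated chlorotitanium Z-enolate; the electrophile adds to the face opposite the benzyl group of the (S)-auxiliary, which sets the centre that becomes C1. The titanium enolate is chosen because alkali-metal enolates tend to O-alkylate with α-chloro ethers.

Step 3
Reactants: 6 (4S)-4-benzyl-3-[(2R)-2-[(benzyloxy)methyl]hex-5-enoyl]-1,3-oxazolidin-2-one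
Product: 7 (2S)-2-[(benzyloxy)methyl]hex-5-en-1-ol
Conditions: LiBH4, MeOH (1 equiv), Et2O, 0 °C
Reagents that add atoms: none
Why: Reductive cleavage of the N-acyl oxazolidinone by LiBH4 gives the primary alcohol without touching the stereocentre and returns the auxiliary.

Step 4
Reactants: 7 (2S)-2-[(benzyloxy)methyl]hex-5-en-1-ol
Product: 8 (2R)-2-[(benzyloxy)methyl]hex-5-enal
Conditions: TEMPO (cat.), PhI(OAc)2, CH2Cl2, rt
Reagents that add atoms: none
Why: Oxoammonium (TEMPO) oxidation stops at the aldehyde under nearly neutral conditions, so the α-centre of the β-alkoxy aldehyde is neither epimerised nor lost by elimination; the aldehyde is used at once.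

Step 5
Reactants: 8 (2R)-2-[(benzyloxy)methyl]hex-5-enal
Product: 9 (3S)-3-[(benzyloxy)methyl]hept-6-en-1-yne
Conditions: dimethyl (1-diazo-2-oxopropyl)phosphonate, K2CO3, MeOH, 0 °C → rt
Reagents that add atoms: dimethyl (1-diazo-2-oxopropyl)phosphonate, `CC(=O)C(=[N+]=[N-])P(=O)(OC)OC`
Why: Ohira–Bestmann (Seyferth–Gilbert) homologation converts the aldehyde into the terminal alkyne under mild carbonate conditions that preserve α-centres of β-alkoxy aldehydes.

Step 6
Reactants: 9 (3S)-3-[(benzyloxy)methyl]hept-6-en-1-yne
Product: 11 (2E,4S)-4-[(benzyloxy)methyl]-3-methylocta-2,7-dien-1-ol, via alkenyl(dimethyl)alane 10 (not isolated)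
Conditions: AlMe3, Cp2ZrCl2 (cat.), CH2Cl2, 0 °C → rt; then n-BuLi, THF, −78 °C; (CH2O)n, → rt
Reagents that add atoms: trimethylaluminium, `C[Al](C)C`; formaldehyde (from paraformaldehyde), `C=O`
Why: Negishi zirconium-catalysed carboalumination adds methyl and aluminium syn across the terminal alkyne (methyl to the internal carbon), and the derived alanate is hydroxymethylated with retention, so the E-trisubstituted allylic alcohol results directly. The isolated terminal alkene does not react under these conditions, and no olefination of an epimerisable β-alkoxy ketone is needed.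

Step 7
Reactants: 11 (2E,4S)-4-[(benzyloxy)methyl]-3-methylocta-2,7-dien-1-ol
Product: 12 (2E,4S)-4-[(benzyloxy)methyl]-1-bromo-3-methylocta-2,7-diene
Conditions: CBr4, PPh3, CH2Cl2, 0 °C
Reagents that add atoms: tetrabromomethane, `BrC(Br)(Br)Br`
Why: Appel bromination of the primary allylic alcohol under neutral conditions; substitution at the unhindered CH2 keeps the alkene geometry.

Step 8
Reactants: 13 but-3-yn-1-ol
Product: 15 4-(trimethylsilyl)but-3-yn-1-ol, via O-silylated C-silyl alkyne 14 (not isolated)
Conditions: EtMgBr (2.2 equiv), THF, 0 °C → reflux; Me3SiCl (2.2 equiv); then aq. H2SO4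
Reagents that add atoms: chlorotrimethylsilane, `C[Si](C)(C)Cl`
Why: Double deprotonation (O–H and alkyne C–H) and silylation, followed by acidic cleavage of the labile O–Si bond, leaves the C-silylated alkyne.

Step 9
Reactants: 15 4-(trimethylsilyl)but-3-yn-1-ol
Product: 16 (3Z)-4-(trimethylsilyl)but-3-en-1-ol
Conditions: H2 (1 atm), Ni(OAc)2, NaBH4, H2NCH2CH2NH2, EtOH, rt
Reagents that add atoms: none
Why: Semihydrogenation over nickel boride moderated by ethylenediamine delivers hydrogen syn and stops at the alkene, which fixes the Z-vinylsilane geometry needed for ring B closure.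

Step 10
Reactants: 16 (3Z)-4-(trimethylsilyl)but-3-en-1-ol
Product: 18 (3Z)-4-(trimethylsilyl)but-3-enoic acid, via (3Z)-4-(trimethylsilyl)but-3-enal 17 (not isolated)
Conditions: TEMPO (cat.), NaOCl (cat.), NaClO2, MeCN/aq. phosphate buffer (pH 6.7), 35 °C
Reagents that add atoms: sodium chlorite, `[Na+].[O-]Cl=O`
Why: TEMPO/hypochlorite-catalysed oxidation with chlorite as terminal oxidant takes the alcohol through the aldehyde to the acid at buffered pH, which avoids migration of the β,γ double bond into conjugation.

Step 11
Reactants: 18 (3Z)-4-(trimethylsilyl)but-3-enoic acid; 19 (R)-4-benzyl-1,3-oxazolidin-2-one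
Product: 21 (4R)-4-benzyl-3-[(3Z)-4-(trimethylsilyl)but-3-enoyl]-1,3-oxazolidin-2-one, via mixed pivalic anhydride 20 (not isolated)
Conditions: t-BuCOCl, Et3N, THF, −78 → 0 °C; then lithiated 19 (n-BuLi, THF, −78 °C), −78 → 0 °C
Reagents that add atoms: none
Why: N-acylation of the lithiated oxazolidinone by the mixed anhydride; the short, cold protocol limits amine-mediated isomerisation of the β,γ-unsaturated acyl group.

Step 12
Reactants: 21 (4R)-4-benzyl-3-[(3Z)-4-(trimethylsilyl)but-3-enoyl]-1,3-oxazolidin-2-one; 12 (2E,4S)-4-[(benzyloxy)methyl]-1-bromo-3-methylocta-2,7-diene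
Product: 22 (4R)-4-benzyl-3-[(2R,4E,6S)-6-[(benzyloxy)methyl]-5-methyl-2-[(Z)-2-(trimethylsilyl)ethenyl]deca-4,9-dienoyl]-1,3-oxazolidin-2-one
Conditions: 21 (1.3 equiv), NaN(SiMe3)2, THF, −78 °C; then 12, −78 → −45 °C
Reagents that add atoms: none
Why: Evans asymmetric alkylation, here the deconjugative α-alkylation of the chelated sodium Z-dienolate of a β,γ-unsaturated imide; attack anti to the benzyl group of the (R)-auxiliary sets the centre that becomes C7. α-Attack is kinetically preferred, the γ-carbon is shielded by silicon, and at −78 °C the Z geometry should be retained.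

Step 13
Reactants: 22 (4R)-4-benzyl-3-[(2R,4E,6S)-6-[(benzyloxy)methyl]-5-methyl-2-[(Z)-2-(trimethylsilyl)ethenyl]deca-4,9-dienoyl]-1,3-oxazolidin-2-one
Product: 24 (2R,4E,6S)-6-[(benzyloxy)methyl]-5-methyl-2-[(Z)-2-(trimethylsilyl)ethenyl]deca-4,9-dienoic acid, via peroxy acid 23 (not isolated)
Conditions: LiOH, H2O2, THF/H2O, 0 °C; then Na2SO3; then HCl to pH 3
Reagents that add atoms: hydrogen peroxide, `OO`
Why: Hydroperoxide cleaves the exocyclic imide carbonyl selectively; this weakly basic nucleophile at 0 °C spares the doubly activated C7–H, and sulfite reduces the peroxy acid before acidification.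

Step 14
Reactants: 24 (2R,4E,6S)-6-[(benzyloxy)methyl]-5-methyl-2-[(Z)-2-(trimethylsilyl)ethenyl]deca-4,9-dienoic acid
Product: 25 methyl (2R,4E,6S)-6-[(benzyloxy)methyl]-5-methyl-2-[(Z)-2-(trimethylsilyl)ethenyl]deca-4,9-dienoate
Conditions: Me3SiCHN2, PhMe/MeOH, 0 °C → rt
Reagents that add atoms: (trimethylsilyl)diazomethane, `C[Si](C)(C)C=[N+]=[N-]`
Why: Base-free esterification through diazomethane generated in situ gives the β,γ-unsaturated methyl ester without epimerisation or double-bond migration.

Step 15
Reactants: 25 methyl (2R,4E,6S)-6-[(benzyloxy)methyl]-5-methyl-2-[(Z)-2-(trimethylsilyl)ethenyl]deca-4,9-dienoate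
Product: 26 methyl (2R,4E,6S)-6-[(benzyloxy)methyl]-5-methyl-9-oxo-2-[(Z)-2-(trimethylsilyl)ethenyl]dec-4-enoate
Conditions: PdCl2 (10 mol %), CuCl, O2 (1 atm), DMF/H2O (7:1), rt
Reagents that add atoms: water, `O`
Why: Tsuji–Wacker oxidation is selective for the monosubstituted terminal alkene (Markovnikov hydroxypalladation, then β-hydride elimination); the trisubstituted alkene and the hindered internal Z-vinylsilane should react far more slowly. Unveiling the ketone last means it never meets an enolate or an organoaluminium reagent.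

Step 16
Reactants: 26 methyl (2R,4E,6S)-6-[(benzyloxy)methyl]-5-methyl-9-oxo-2-[(Z)-2-(trimethylsilyl)ethenyl]dec-4-enoate
Product: 27 methyl (2R,4aR,5S,8R,8aS)-5-[(benzyloxy)methyl]-8-hydroxy-4a,8-dimethyl-1,2,4a,5,6,7,8,8a-octahydronaphthalene-2-carboxylate
Conditions: MeAlCl2 (3 equiv), CH2Cl2, −78 → −20 °C; aq. NaHCO3
Reagents that add atoms: none
Why: Proposed new method: MeAlCl2 binds the methyl ketone (and, in excess, the ester and ether oxygens); C5 of the E-trisubstituted alkene attacks the activated carbonyl carbon to form C4–C5 (ring A, 6-endo with respect to the alkene), and the tertiary C10 cation is taken at the silicon-bearing carbon C9 of the Z-vinylsilane (ring B, 6-endo), after which loss of silicon from the β-silyl cation leaves the C8=C9 alkene. The closest known reaction types are the acetal-initiated, vinylsilane-terminated cation–olefin bicyclisation to trans-decalins and the alkylaluminium halide-promoted cyclisation of simple olefinic ketones; a methyl ketone as initiator of such a bicyclisation is the new element. Antiperiplanar addition across the E-alkene in a chair–chair array sets C5–H and the C10 methyl trans, so both centres follow from the alkene geometry. The absolute sense of the fold is fixed by the existing C1 and C7 centres, whose benzyloxymethyl and ester groups take equatorial sites. At C4 the ketone methyl prefers the equatorial position, away from the developing axial C10 methyl, so the aluminium-bound oxygen becomes axial. The step needs termination to outrun hydride or alkyl shifts and proton loss of the zwitterion: the Z geometry places silicon for ipso attack in a six-membered ring, the methylaluminium reagent scavenges protons, and full complexation of the ester carbonyl keeps it from capturing the C10 cation as a lactone.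

Step 17
Reactants: 27 methyl (2R,4aR,5S,8R,8aS)-5-[(benzyloxy)methyl]-8-hydroxy-4a,8-dimethyl-1,2,4a,5,6,7,8,8a-octahydronaphthalene-2-carboxylate
Product: 28 methyl (2S,4aR,5S,8R,8aS)-8-hydroxy-5-(hydroxymethyl)-4a,8-dimethyldecahydronaphthalene-2-carboxylate
Conditions: H2 (1 atm), 10% Pd/C, EtOAc/EtOH, rt
Reagents that add atoms: none
Why: Heterogeneous hydrogenation saturates the cis-disubstituted C8=C9 alkene and hydrogenolyses the benzyl ether in one operation; no stereocentre is formed and C7 ceases to be allylic.

Step 18
Reactants: 28 methyl (2S,4aR,5S,8R,8aS)-8-hydroxy-5-(hydroxymethyl)-4a,8-dimethyldecahydronaphthalene-2-carboxylate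
Product: 30 (1R,4S,4aR,7S,8aS)-4-(hydroxymethyl)-7-(2-hydroxypropan-2-yl)-1,4a-dimethyldecahydronaphthalen-1-ol, via methyl ketone 29 (not isolated)
Conditions: MeMgBr (8 equiv), THF, 0 °C → rt; aq. NH4Cl
Reagents that add atoms: methylmagnesium bromide, `C[Mg]Br`
Why: Double Grignard addition to the methyl ester through the methyl ketone gives the tertiary carbinol; the two hydroxyl groups are carried as magnesium alkoxides, hence the excess.

Step 19
Reactants: 30 (1R,4S,4aR,7S,8aS)-4-(hydroxymethyl)-7-(2-hydroxypropan-2-yl)-1,4a-dimethyldecahydronaphthalen-1-ol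
Product: 31 (1S,4R,4aS,6S,8aS)-4-hydroxy-6-(2-hydroxypropan-2-yl)-4,8a-dimethyldecahydronaphthalene-1-carbaldehyde
Conditions: TEMPO (cat.), PhI(OAc)2, CH2Cl2, rt
Reagents that add atoms: none
Why: Oxoammonium (TEMPO) oxidation acts only on the primary alcohol and stops at the aldehyde; the two tertiary alcohols cannot be oxidised, and the equatorial C1 aldehyde is the thermodynamically preferred epimer.

Step 20
Reactants: 31 (1S,4R,4aS,6S,8aS)-4-hydroxy-6-(2-hydroxypropan-2-yl)-4,8a-dimethyldecahydronaphthalene-1-carbaldehyde; 32 3,5-dimethoxyphenol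
Product: 35 2-[(1R)-1-[(1R,4R,4aS,6S,8aR)-4-hydroxy-6-(2-hydroxypropan-2-yl)-4,8a-dimethyldecahydronaphthalen-1-yl]-3-methylbutyl]-3,5-dimethoxyphenol, via ortho-hydroxybenzylic alcohol adduct 33 (not isolated), via ortho-quinone methide 34 (not isolated)
Conditions: 32 (1.1 equiv), EtMgBr, Et2O then PhMe, 0 °C; 31, 0 °C → rt; then i-BuMgBr (6 equiv), −20 °C → rt; aq. NH4Cl
Reagents that add atoms: isobutylmagnesium bromide, `CC(C)C[Mg]Br`
Why: Ortho-selective, magnesium-templated hydroxyalkylation of the phenoxide by the aldehyde, elimination of the doubly methoxy-activated adduct to the ortho-quinone methide, and 1,4-addition of the Grignard reagent with rearomatisation build both bonds at C1′ in one flask. C1′ is set under 1,3-allylic strain control: C1–H lies in the plane of the methide, so the nucleophile enters past C2 and away from quaternary C10, which corresponds to the required (R) configuration. The tertiary alcohols ride through as magnesium alkoxides.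

Step 21
Reactants: 35 2-[(1R)-1-[(1R,4R,4aS,6S,8aR)-4-hydroxy-6-(2-hydroxypropan-2-yl)-4,8a-dimethyldecahydronaphthalen-1-yl]-3-methylbutyl]-3,5-dimethoxyphenol
Product: 36 2-[(1R)-1-[(1R,4R,4aS,6S,8aR)-4-hydroxy-6-(2-hydroxypropan-2-yl)-4,8a-dimethyldecahydronaphthalen-1-yl]-3-methylbutyl]-1,3,5-trimethoxybenzene
Conditions: MeI, K2CO3, acetone, reflux
Reagents that add atoms: iodomethane, `CI`
Why: Williamson O-methylation of the phenol; K2CO3 does not deprotonate the tertiary alcohols, which stay free.

Step 22
Reactants: 36 2-[(1R)-1-[(1R,4R,4aS,6S,8aR)-4-hydroxy-6-(2-hydroxypropan-2-yl)-4,8a-dimethyldecahydronaphthalen-1-yl]-3-methylbutyl]-1,3,5-trimethoxybenzene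
Product: 38 5-[(1R)-1-[(1R,4R,4aS,6S,8aR)-4-hydroxy-6-(2-hydroxypropan-2-yl)-4,8a-dimethyldecahydronaphthalen-1-yl]-3-methylbutyl]-2,4,6-trimethoxybenzene-1,3-dicarbaldehyde, via monoformyl α-amino alkoxide 37 (not isolated)
Conditions: n-BuLi (3.3 equiv), TMEDA, THF, 0 °C; DMF (1.1 equiv), −78 → 0 °C; n-BuLi (2 equiv), 0 °C; DMF, → rt; aq. NH4Cl
Reagents that add atoms: N,N-dimethylformamide, `CN(C)C=O`
Why: Iterated directed ortho-lithiation and formylation: each aryl C–H lies between two methoxy groups, and the first formyl group is carried as its lithium α-amino alkoxide (in situ protection) through the second lithiation. The tertiary alcohols are tolerated as lithium alkoxides, which a Lewis-acid-mediated Rieche or Vilsmeier–Haack formylation would not allow.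

Step 23
Reactants: 38 5-[(1R)-1-[(1R,4R,4aS,6S,8aR)-4-hydroxy-6-(2-hydroxypropan-2-yl)-4,8a-dimethyldecahydronaphthalen-1-yl]-3-methylbutyl]-2,4,6-trimethoxybenzene-1,3-dicarbaldehyde
Product: 39 5-[(1R)-1-[(1R,4R,4aS,6S,8aR)-4-hydroxy-6-(2-hydroxypropan-2-yl)-4,8a-dimethyldecahydronaphthalen-1-yl]-3-methylbutyl]-2,4,6-trihydroxybenzene-1,3-dicarbaldehyde
Conditions: EtSNa (excess), DMF, 110 °C; then dilute HCl, 0 °C
Reagents that add atoms: none
Why: Nucleophilic demethylation by thiolate at the methyl carbons; every methoxy group is ortho or para to a formyl group, so the aryloxide leaving groups are stabilised. The basic conditions spare the tertiary alcohols that a boron or aluminium halide would ionise.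

Compound list

```
1 | hex-5-enoic acid | C=CCCCC(=O)O | starting material
2 | (S)-4-benzyl-1,3-oxazolidin-2-one | O=C1N[C@@H](Cc2ccccc2)CO1 | starting material
3 | hex-5-enoic pivalic anhydride | C=CCCCC(=O)OC(=O)C(C)(C)C | intermediate (not isolated)
4 | (4S)-4-benzyl-3-(hex-5-enoyl)-1,3-oxazolidin-2-one | C=CCCCC(=O)N1[C@@H](Cc2ccccc2)COC1=O | intermediate
5 | benzyl chloromethyl ether | ClCOCc1ccccc1 | starting material
6 | (4S)-4-benzyl-3-[(2R)-2-[(benzyloxy)methyl]hex-5-enoyl]-1,3-oxazolidin-2-one | C=CCC[C@H](COCc1ccccc1)C(=O)N1[C@@H](Cc2ccccc2)COC1=O | intermediate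
7 | (2S)-2-[(benzyloxy)methyl]hex-5-en-1-ol | C=CCC[C@H](COCc1ccccc1)CO | intermediate
8 | (2R)-2-[(benzyloxy)methyl]hex-5-enal | C=CCC[C@H](COCc1ccccc1)C=O | intermediate
9 | (3S)-3-[(benzyloxy)methyl]hept-6-en-1-yne | C=CCC[C@H](COCc1ccccc1)C#C | intermediate
10 | [(1E,3S)-3-[(benzyloxy)methyl]-2-methylhepta-1,6-dien-1-yl]dimethylalane | C=CCC[C@H](COCc1ccccc1)/C(C)=C/[Al](C)C | intermediate (not isolated)
11 | (2E,4S)-4-[(benzyloxy)methyl]-3-methylocta-2,7-dien-1-ol | C=CCC[C@H](COCc1ccccc1)/C(C)=C/CO | intermediate
12 | (2E,4S)-4-[(benzyloxy)methyl]-1-bromo-3-methylocta-2,7-diene | C=CCC[C@H](COCc1ccccc1)/C(C)=C/CBr | intermediate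
13 | but-3-yn-1-ol | C#CCCO | starting material
14 | trimethyl{[4-(trimethylsilyl)but-3-yn-1-yl]oxy}silane | C[Si](C)(C)C#CCCO[Si](C)(C)C | intermediate (not isolated)
15 | 4-(trimethylsilyl)but-3-yn-1-ol | C[Si](C)(C)C#CCCO | intermediate
16 | (3Z)-4-(trimethylsilyl)but-3-en-1-ol | C[Si](C)(C)/C=C\CCO | intermediate
17 | (3Z)-4-(trimethylsilyl)but-3-enal | C[Si](C)(C)/C=C\CC=O | intermediate (not isolated)
18 | (3Z)-4-(trimethylsilyl)but-3-enoic acid | C[Si](C)(C)/C=C\CC(=O)O | intermediate
19 | (R)-4-benzyl-1,3-oxazolidin-2-one | O=C1N[C@H](Cc2ccccc2)CO1 | starting material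
20 | (3Z)-4-(trimethylsilyl)but-3-enoic pivalic anhydride | C[Si](C)(C)/C=C\CC(=O)OC(=O)C(C)(C)C | intermediate (not isolated)
21 | (4R)-4-benzyl-3-[(3Z)-4-(trimethylsilyl)but-3-enoyl]-1,3-oxazolidin-2-one | C[Si](C)(C)/C=C\CC(=O)N1[C@H](Cc2ccccc2)COC1=O | intermediate
22 | (4R)-4-benzyl-3-[(2R,4E,6S)-6-[(benzyloxy)methyl]-5-methyl-2-[(Z)-2-(trimethylsilyl)ethenyl]deca-4,9-dienoyl]-1,3-oxazolidin-2-one | C=CCC[C@H](COCc1ccccc1)/C(C)=C/C[C@@H](C(=O)N1[C@H](Cc2ccccc2)COC1=O)/C=C\[Si](C)(C)C | intermediate
23 | (2R,4E,6S)-6-[(benzyloxy)methyl]-5-methyl-2-[(Z)-2-(trimethylsilyl)ethenyl]deca-4,9-dieneperoxoic acid | C=CCC[C@H](COCc1ccccc1)/C(C)=C/C[C@@H](C(=O)OO)/C=C\[Si](C)(C)C | intermediate (not isolated)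
24 | (2R,4E,6S)-6-[(benzyloxy)methyl]-5-methyl-2-[(Z)-2-(trimethylsilyl)ethenyl]deca-4,9-dienoic acid | C=CCC[C@H](COCc1ccccc1)/C(C)=C/C[C@@H](C(=O)O)/C=C\[Si](C)(C)C | intermediate
25 | methyl (2R,4E,6S)-6-[(benzyloxy)methyl]-5-methyl-2-[(Z)-2-(trimethylsilyl)ethenyl]deca-4,9-dienoate | C=CCC[C@H](COCc1ccccc1)/C(C)=C/C[C@@H](C(=O)OC)/C=C\[Si](C)(C)C | intermediate
26 | methyl (2R,4E,6S)-6-[(benzyloxy)methyl]-5-methyl-9-oxo-2-[(Z)-2-(trimethylsilyl)ethenyl]dec-4-enoate | CC(=O)CC[C@H](COCc1ccccc1)/C(C)=C/C[C@@H](C(=O)OC)/C=C\[Si](C)(C)C | intermediate (precursor of the key step)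
27 | methyl (2R,4aR,5S,8R,8aS)-5-[(benzyloxy)methyl]-8-hydroxy-4a,8-dimethyl-1,2,4a,5,6,7,8,8a-octahydronaphthalene-2-carboxylate | c1ccccc1COC[C@H]1CC[C@@](C)(O)[C@H]2C[C@@H](C(=O)OC)C=C[C@]12C | intermediate (product of the key step)
28 | methyl (2S,4aR,5S,8R,8aS)-8-hydroxy-5-(hydroxymethyl)-4a,8-dimethyldecahydronaphthalene-2-carboxylate | OC[C@H]1CC[C@@](C)(O)[C@H]2C[C@@H](C(=O)OC)CC[C@]12C | intermediate
29 | 1-[(2S,4aR,5S,8R,8aS)-8-hydroxy-5-(hydroxymethyl)-4a,8-dimethyldecahydronaphthalen-2-yl]ethan-1-one | OC[C@H]1CC[C@@](C)(O)[C@H]2C[C@@H](C(C)=O)CC[C@]12C | intermediate (not isolated)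
30 | (1R,4S,4aR,7S,8aS)-4-(hydroxymethyl)-7-(2-hydroxypropan-2-yl)-1,4a-dimethyldecahydronaphthalen-1-ol | OC[C@H]1CC[C@@](C)(O)[C@H]2C[C@@H](C(C)(C)O)CC[C@]12C | intermediate
31 | (1S,4R,4aS,6S,8aS)-4-hydroxy-6-(2-hydroxypropan-2-yl)-4,8a-dimethyldecahydronaphthalene-1-carbaldehyde | O=C[C@H]1CC[C@@](C)(O)[C@H]2C[C@@H](C(C)(C)O)CC[C@]12C | intermediate
32 | 3,5-dimethoxyphenol | COc1cc(O)cc(OC)c1 | starting material
33 | 2-{hydroxy[(1S,4R,4aS,6S,8aR)-4-hydroxy-6-(2-hydroxypropan-2-yl)-4,8a-dimethyldecahydronaphthalen-1-yl]methyl}-3,5-dimethoxyphenol (carbinol carbon unassigned; present as its magnesium salt) | COc1cc(OC)c(C(O)[C@H]2CC[C@@](C)(O)[C@H]3C[C@@H](C(C)(C)O)CC[C@]23C)c(O)c1 | intermediate (not isolated)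
34 | 6-{[(1R,4R,4aS,6S,8aR)-4-hydroxy-6-(2-hydroxypropan-2-yl)-4,8a-dimethyldecahydronaphthalen-1-yl]methylidene}-3,5-dimethoxycyclohexa-2,4-dien-1-one (methide geometry unassigned) | O=C1C=C(OC)C=C(OC)C1=C[C@H]3CC[C@@](C)(O)[C@H]4C[C@@H](C(C)(C)O)CC[C@]34C | intermediate (not isolated)
35 | 2-[(1R)-1-[(1R,4R,4aS,6S,8aR)-4-hydroxy-6-(2-hydroxypropan-2-yl)-4,8a-dimethyldecahydronaphthalen-1-yl]-3-methylbutyl]-3,5-dimethoxyphenol | CC(C)C[C@@H](c1c(O)cc(OC)cc1OC)[C@H]1CC[C@@](C)(O)[C@H]2C[C@@H](C(C)(C)O)CC[C@]12C | intermediate
36 | 2-[(1R)-1-[(1R,4R,4aS,6S,8aR)-4-hydroxy-6-(2-hydroxypropan-2-yl)-4,8a-dimethyldecahydronaphthalen-1-yl]-3-methylbutyl]-1,3,5-trimethoxybenzene | CC(C)C[C@@H](c1c(OC)cc(OC)cc1OC)[C@H]1CC[C@@](C)(O)[C@H]2C[C@@H](C(C)(C)O)CC[C@]12C | intermediate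
37 | monoformyl α-amino alkoxide of 36, drawn as the neutral (dimethylamino)carbinol (carbinol carbon unassigned; present as its lithium salt) | CC(C)C[C@@H](c1c(OC)cc(OC)c(C(O)N(C)C)c1OC)[C@H]1CC[C@@](C)(O)[C@H]2C[C@@H](C(C)(C)O)CC[C@]12C | intermediate (not isolated)
38 | 5-[(1R)-1-[(1R,4R,4aS,6S,8aR)-4-hydroxy-6-(2-hydroxypropan-2-yl)-4,8a-dimethyldecahydronaphthalen-1-yl]-3-methylbutyl]-2,4,6-trimethoxybenzene-1,3-dicarbaldehyde | CC(C)C[C@@H](c1c(OC)c(C=O)c(OC)c(C=O)c1OC)[C@H]1CC[C@@](C)(O)[C@H]2C[C@@H](C(C)(C)O)CC[C@]12C | intermediate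
39 | 5-[(1R)-1-[(1R,4R,4aS,6S,8aR)-4-hydroxy-6-(2-hydroxypropan-2-yl)-4,8a-dimethyldecahydronaphthalen-1-yl]-3-methylbutyl]-2,4,6-trihydroxybenzene-1,3-dicarbaldehyde (CNP0409870.6) | CC(C)C[C@@H](c1c(O)c(C=O)c(O)c(C=O)c1O)[C@H]1CC[C@@](C)(O)[C@H]2C[C@@H](C(C)(C)O)CC[C@]12C | target
```

Total step count: 23. Longest linear sequence: 19 steps (steps 1–7 and 12–23); steps 8–11 form the second branch, which joins at step 12.

Least certain steps

Step 16 (the step that goes beyond known chemistry).
- What may go wrong: the zwitterion formed after ring A closure is diverted before ring B closes, by 1,2-hydride or alkyl shift, by proton loss to monocyclic ene-type alcohols, or by reversal of the addition to the ketone. Face selectivity at C4 may also be low. A ketone–aluminium complex is a weaker and more reversible initiator than an oxocarbenium ion.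
- Fallback with known chemistry, from 26 back to 27: 26 is converted with ethylene glycol (pyridinium tosylate, benzene, reflux) into its dioxolane ketal F1. SnCl4 in CH2Cl2 at −78 °C opens the dioxolane to an oxocarbenium ion, which starts the acetal-type, vinylsilane-terminated bicyclisation and gives the C4 2-hydroxyethyl ether F2. Iodination (I2, PPh3, imidazole) gives the 2-iodoethyl ether F3, and zinc dust in refluxing ethanol removes the two-carbon unit by reductive β-elimination to give 27.

Step 20.
- What may go wrong: the ortho-quinone methide is consumed before the Grignard reagent adds, or face selectivity at C1′ is insufficient. Competing paths are addition of a second phenoxide, a 1,5-hydrogen shift to a styrene, hydride transfer from the β-branched Grignard reagent, and intramolecular capture by the C4 alkoxide. They compete because the methide forms here at a temperature at which they are not frozen out.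
- Fallback, from 31 and 32 back to 35: the hydroxyalkylation is run alone and adduct 33 is isolated. Its phenol is acylated selectively (Boc2O, i-Pr2NEt, cat. DMAP) to the aryl tert-butyl carbonate F4. i-BuMgBr at −78 °C then deprotonates the benzylic alcohol, the carbonate migrates to that oxygen and is expelled, and the ortho-quinone methide 34 formed at low temperature is trapped at once by excess Grignard reagent to give 35.

Step 12.
- What may go wrong: loss of stereochemical integrity at C7. The α-hydrogen is activated by both the imide and the vinyl group, so low face selectivity, epimerisation, migration of the double bond into conjugation, or scrambling of the Z geometry through the silyl-stabilised dienolate can occur during alkylation or auxiliary removal.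
- Fallback, from 18 and 12 back to 28: 18 is esterified (Me3SiCHN2) to methyl (3Z)-4-(trimethylsilyl)but-3-enoate F5. Its lithium enolate (LDA, THF, −78 °C) is alkylated with 12 to give 25 together with its C2 epimer F6, two steps shorter than the auxiliary route. The mixture is carried through steps 15–17, the epimeric series being ketone F7, bicyclic ester F8 (C1 alone should dictate the fold) and saturated hydroxy ester F9. NaOMe in MeOH then equilibrates the ester of F9 to the equatorial position, which is 28.

Step 15.
- What may go wrong: loss of chemoselectivity in the palladium-mediated oxidation, by attack on or desilylation of the vinylsilane, or by palladium hydride-mediated migration of the terminal or the β,γ double bond.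
- Fallback, from 11 back to 26: the same oxidation is run on 11, before any vinylsilane is present, to give keto alcohol F10. Appel bromination gives keto bromide F11. Alkylation of the sodium enolate of 21 gives keto imide F12; the imide enolate is far less basic than a ketone enolate and the allylic bromide reacts at −78 °C. LiOH/H2O2 gives keto acid F13, and Me3SiCHN2 gives 26.

Step 22.
- What may go wrong: incomplete second metalation. The arene already carries an α-amino alkoxide and the molecule two further alkoxides, so deprotonation slows and butyllithium may instead attack the masked aldehyde, leaving monoaldehyde.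
- Fallback, from 36 back to 38: electrophilic dibromination (N-bromosuccinimide, 2 equiv, MeCN, 0 °C) gives dibromide F14. Double bromine–lithium exchange (t-BuLi, THF, −78 °C) followed by DMF gives 38.

## Further compounds

```
F1 | step 16 | methyl (2R,4E,6S)-6-[(benzyloxy)methyl]-5-methyl-8-(2-methyl-1,3-dioxolan-2-yl)-2-[(Z)-2-(trimethylsilyl)ethenyl]oct-4-enoate | CC1(CC[C@H](COCc2ccccc2)/C(C)=C/C[C@@H](C(=O)OC)/C=C\[Si](C)(C)C)OCCO1
F2 | step 16 | methyl (2R,4aR,5S,8R,8aS)-5-[(benzyloxy)methyl]-8-(2-hydroxyethoxy)-4a,8-dimethyl-1,2,4a,5,6,7,8,8a-octahydronaphthalene-2-carboxylate | c1ccccc1COC[C@H]1CC[C@@](C)(OCCO)[C@H]2C[C@@H](C(=O)OC)C=C[C@]12C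
F3 | step 16 | methyl (2R,4aR,5S,8R,8aS)-5-[(benzyloxy)methyl]-8-(2-iodoethoxy)-4a,8-dimethyl-1,2,4a,5,6,7,8,8a-octahydronaphthalene-2-carboxylate | c1ccccc1COC[C@H]1CC[C@@](C)(OCCI)[C@H]2C[C@@H](C(=O)OC)C=C[C@]12C
F4 | step 20 | tert-butyl 2-{hydroxy[(1S,4R,4aS,6S,8aR)-4-hydroxy-6-(2-hydroxypropan-2-yl)-4,8a-dimethyldecahydronaphthalen-1-yl]methyl}-3,5-dimethoxyphenyl carbonate (carbinol carbon unassigned) | COc1cc(OC)c(C(O)[C@H]2CC[C@@](C)(O)[C@H]3C[C@@H](C(C)(C)O)CC[C@]23C)c(OC(=O)OC(C)(C)C)c1
F5 | step 12 | methyl (3Z)-4-(trimethylsilyl)but-3-enoate | C[Si](C)(C)/C=C\CC(=O)OC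
F6 | step 12 | methyl (2S,4E,6S)-6-[(benzyloxy)methyl]-5-methyl-2-[(Z)-2-(trimethylsilyl)ethenyl]deca-4,9-dienoate | C=CCC[C@H](COCc1ccccc1)/C(C)=C/C[C@H](C(=O)OC)/C=C\[Si](C)(C)C
F7 | step 12 | methyl (2S,4E,6S)-6-[(benzyloxy)methyl]-5-methyl-9-oxo-2-[(Z)-2-(trimethylsilyl)ethenyl]dec-4-enoate | CC(=O)CC[C@H](COCc1ccccc1)/C(C)=C/C[C@H](C(=O)OC)/C=C\[Si](C)(C)C
F8 | step 12 | methyl (2S,4aR,5S,8R,8aS)-5-[(benzyloxy)methyl]-8-hydroxy-4a,8-dimethyl-1,2,4a,5,6,7,8,8a-octahydronaphthalene-2-carboxylate | c1ccccc1COC[C@H]1CC[C@@](C)(O)[C@H]2C[C@H](C(=O)OC)C=C[C@]12C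
F9 | step 12 | methyl (2R,4aR,5S,8R,8aS)-8-hydroxy-5-(hydroxymethyl)-4a,8-dimethyldecahydronaphthalene-2-carboxylate | OC[C@H]1CC[C@@](C)(O)[C@H]2C[C@H](C(=O)OC)CC[C@]12C
F10 | step 15 | (5S,6E)-5-[(benzyloxy)methyl]-8-hydroxy-6-methyloct-6-en-2-one | CC(=O)CC[C@H](COCc1ccccc1)/C(C)=C/CO
F11 | step 15 | (5S,6E)-5-[(benzyloxy)methyl]-8-bromo-6-methyloct-6-en-2-one | CC(=O)CC[C@H](COCc1ccccc1)/C(C)=C/CBr
F12 | step 15 | (4R)-4-benzyl-3-[(2R,4E,6S)-6-[(benzyloxy)methyl]-5-methyl-9-oxo-2-[(Z)-2-(trimethylsilyl)ethenyl]dec-4-enoyl]-1,3-oxazolidin-2-one | CC(=O)CC[C@H](COCc1ccccc1)/C(C)=C/C[C@@H](C(=O)N1[C@H](Cc2ccccc2)COC1=O)/C=C\[Si](C)(C)C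
F13 | step 15 | (2R,4E,6S)-6-[(benzyloxy)methyl]-5-methyl-9-oxo-2-[(Z)-2-(trimethylsilyl)ethenyl]dec-4-enoic acid | CC(=O)CC[C@H](COCc1ccccc1)/C(C)=C/C[C@@H](C(=O)O)/C=C\[Si](C)(C)C
F14 | step 22 | 2,4-dibromo-6-[(1R)-1-[(1R,4R,4aS,6S,8aR)-4-hydroxy-6-(2-hydroxypropan-2-yl)-4,8a-dimethyldecahydronaphthalen-1-yl]-3-methylbutyl]-1,3,5-trimethoxybenzene | CC(C)C[C@@H](c1c(OC)c(Br)c(OC)c(Br)c1OC)[C@H]1CC[C@@](C)(O)[C@H]2C[C@@H](C(C)(C)O)CC[C@]12C
A1 | alternative 1 | side-chain siloxyalkyne: triisopropylsilyl ynol ether carrying at its propargylic carbon the isobutyl group and the bis(triethylsilyl)-protected decalin | CC(C)C[C@@H](C#CO[Si](C(C)C)(C(C)C)C(C)C)[C@H]1CC[C@@](C)(O[Si](CC)(CC)CC)[C@H]2C[C@@H](C(C)(C)O[Si](CC)(CC)CC)CC[C@]12C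
A2 | alternative 1 | 3-ethoxycyclobut-2-en-1-one | CCOC1=CC(=O)C1
A3 | alternative 1 | 2-alkyl-5-ethoxy-3-(triisopropylsilyloxy)phenol with the bis(triethylsilyl)-protected decalin side chain | CC(C)C[C@@H](c1c(O[Si](C(C)C)(C(C)C)C(C)C)cc(OCC)cc1O)[C@H]1CC[C@@](C)(O[Si](CC)(CC)CC)[C@H]2C[C@@H](C(C)(C)O[Si](CC)(CC)CC)CC[C@]12C
A4 | alternative 2 | carone (3,7,7-trimethylbicyclo[4.1.0]heptan-2-one, cyclopropane configured as in A6) | O=C1[C@@H]2[C@@H](C2(C)C)CCC1C
A5 | alternative 2 | methyl (E)-4-oxohex-2-enoate | CCC(=O)/C=C/C(=O)OC
A6 | alternative 2 | tricyclic cyclopropyl enone with the C1 ester and the angular methyl | COC(=O)[C@H]1CC(=O)C(C)=C2[C@@H]3[C@@H](C3(C)C)CC[C@]12C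
A7 | alternative 3 | eudesmane C1 aldehyde (identical with 31) | O=C[C@H]1CC[C@@](C)(O)[C@H]2C[C@@H](C(C)(C)O)CC[C@]12C
A8 | alternative 3 | bromomagnesium 3,5-dimethoxyphenoxide | COc1cc(OC)cc(O[Mg]Br)c1
A9 | alternative 3 | isobutylmagnesium bromide | CC(C)C[Mg]Br
A10 | alternative 3 | 2-alkyl-3,5-dimethoxyphenol with the complete carbon skeleton (identical with 35) | CC(C)C[C@@H](c1c(O)cc(OC)cc1OC)[C@H]1CC[C@@](C)(O)[C@H]2C[C@@H](C(C)(C)O)CC[C@]12C
```
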